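The ratio of the free catalyst charges of zeta to gamma is 3.65, and the choice of which recipe to charge for 8.0 min hangs on how far that ratio carries into the fraction of starting material left.

common to all: reagent 0.338 M
- ash: starting material 0.26 M; free catalyst 0.23 mM; temperature 15 °C; run made earlier
- maple: starting material 0.26 M; free catalyst 0.93 mM; temperature 26 °C; run made earlier
- oak: starting material 0.24 M; free catalyst 0.73 mM; temperature 15 °C; run made earlier
- zeta: starting material 0.26 M; free catalyst 0.73 mM; temperature 20 °C; time 8.0 min
- gamma: starting material 0.12 M; free catalyst 0.20 mM; temperature 20 °C; time 8.0 min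

| run | time / min | target / % | starting material / % |
|---|---|---|---|
| ash | 0.333 | 0.9 | 99.4 |
| ash | 0.500 | 1.3 | 97.8 |
| ash | 0.833 | 2.7 | 97.9 |
| ash | 1.33 | 3.2 | 94.3 |
| ash | 2.50 | 8.2 | 91.4 |
| ash | 4.00 | 11.3 | 89.3 |
| maple | 0.333 | 5.0 | 93.7 |
| maple | 0.500 | 6.3 | 92.9 |
| maple | 0.833 | 12.9 | 88.5 |
| maple | 1.33 | 17.6 | 82.5 |
| maple | 2.50 | 31.5 | 70.7 |
| maple | 4.00 | 43.3 | 56.4 |
| oak | 0.333 | 1.4 | 96.4 |
| oak | 1.00 | 9.7 | 92.1 |
| oak | 2.00 | 19.4 | 82.3 |
| oak | 3.00 | 26.7 | 71.3 |
| oak | 4.00 | 36.2 | 65.7 |

(each reading ± 1 percentage point)

- the flask that ends with the higher amount of target, in percent of the starting material charged, or "neither" when 2 percentage points or less lies between them (zeta / gamma / neither)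
- final target, as a percentage of the starting material charged, in zeta
- final target, as a percentage of the starting material charged, in gamma

- the analysis behind the earlier runs scatters by 1 percentage point, standard deviation

In the last readings, target and starting material add up to 102% in oak and 99.7% in maple, so target is reckoned here as the charge less what is left. The reckoning works with that fraction left, treats the loss as pseudo-first-order, and divides by catalyst and time:

s = ln[ c(starting material, charged) / c(starting material, at t) ] / [ c(free catalyst, charged) · t ]

The last readings of ash, oak and maple give 0.123 mM⁻¹ min⁻¹, 0.144 mM⁻¹ min⁻¹ and 0.154 mM⁻¹ min⁻¹, although free catalyst runs from 0.23 mM to 0.93 mM. Oak and maple bracket zeta's 20 °C, and each has lost more than ash, so that a point of scatter counts for less in them. Their mean is the working value, the catalyst-time constant s = 0.149 mM⁻¹ min⁻¹, read at 0.338 M of reagent and at 0.24 M to 0.26 M of starting material, and applied here as it stands: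

left = exp(−s · c(free catalyst) · t)

zeta: left 41.9%, target 58.1%

gamma: left 78.8%, target 21.2%

The reckoned gap of 37 percentage points stands against a margin of 2 points, so this reckoning charges zeta, though gamma's 0.12 M of starting material lies below the smallest charge read, 0.24 M.

The forecast also names zeta, with 59% for zeta and 25% for gamma, which is higher than the gamma reckoned here, and it cautions: “No run tests concentration well.”

The flask gives zeta, with 58.8% of target in zeta and 30.0% in gamma, which puts gamma 5 points above the forecast for gamma.

    starting material + free catalyst ⇌ catalyst intermediate A (K = 1.86 M⁻¹, k = 72.4 M⁻¹ s⁻¹, Ea = 51.0 kJ mol⁻¹, ΔH = −78.0 kJ mol⁻¹)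
    reagent + catalyst intermediate A → catalyst intermediate B (k = 9.33 M⁻¹ s⁻¹, Ea = 40.0 kJ mol⁻¹)
    catalyst intermediate B ⇌ by-product + catalyst intermediate C (K = 0.120 M, k = 2.83 s⁻¹, Ea = 75.0 kJ mol⁻¹, ΔH = −36.0 kJ mol⁻¹)
    catalyst intermediate C → free catalyst + target (k = 27.5 s⁻¹, Ea = 52.0 kJ mol⁻¹)
    crystals ⇌ by-product, rate k5*(cs5 - [by-product]) while solid is left; crystals form when [by-product] > cs5 (solubility = 0.130 M, k = 0.104 s⁻¹)
    (constants at 20 °C)

Put back into s, zeta's end reads 0.152 mM⁻¹ min⁻¹, close to the working 0.149 mM⁻¹ min⁻¹, while gamma's reads 0.223 mM⁻¹ min⁻¹, 1.47 times zeta's. At the time of the last reading of the ash run, taken without the scatter and with its other settings held, moving its starting-material charge to gamma's lifts target from 12.1% to 18.2%. For zeta's recipe with 1.20 mM of free catalyst, s gives 23.9% left, and that flask ends with 25.2% of its starting material.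

The runs were computed with constants of no real substance, and the scatter is random.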